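**Plan**
- Retrosynthesis: the 2-methyl-enal carbon (at ester level) and the oxygen of the 3-hydroxypropyl chain, which sit cis on the exocyclic double bond, are first tied into an eight-membered α,β-unsaturated lactone (temporary ring). The cyclohexane is then cut between the ring CH that carries the chain, which is the γ-carbon of that enoate, and the neighbouring quaternary C(CH3)(homofarnesyl). This carbon and the adjacent C(CH3)OH are the two carbons of a tetrasubstituted epoxide, so the ring bond is an anti epoxide opening by a dienolate γ-carbon.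
- Further cuts: lactone C–O; the sp2–CH2 bond to the four-carbon chain (B-alkyl Suzuki on a β-keto ester enol triflate); the CH2–CH2 bond beside the epoxide (acetoacetate dianion alkylation); and the same dianion/triflate pair once more, back to farnesyl bromide.
- Forward order: chain (farnesyl bromide → 2-methylgeranylgeraniol → epoxide), second keto ester, tetrasubstituted enoate, eight-membered lactone, cyclohexane last; lactone reduction and allylic oxidation finish.
- Stereochemistry: Sharpless epoxidation sets the (2S,3S) epoxide. The key step carries it to the quaternary carbon (inversion) and the carbinol carbon (retention), sets the ring CH through a chair transition state, and the lactone ring fixes the (Z) geometry of the enal.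

Key step: step 12

Shorthand: homofarnesyl = (3E,7E)-4,8,12-trimethyltrideca-3,7,11-trien-1-yl.
Assumption: any trimethylsilyl group that ends on the tertiary alkoxide in step 12 is lost on the mildly basic aqueous work-up, so 17 is taken as the free tertiary alcohol.

**Step 1**
Reactants: 1 ethyl 2-methyl-3-oxobutanoate; 2 (2E,6E)-farnesyl bromide
Product: 3 ethyl (6E,10E)-2,7,11,15-tetramethyl-3-oxohexadeca-6,10,14-trienoate
Conditions: NaH, THF, 0 °C; n-BuLi, 0 °C; 2, 0 °C; aq NH4Cl
Reagents that add atoms: none
Why: Acetoacetate dianion alkylation, in which the more basic terminal (γ) carbanion should displace the primary allylic bromide by SN2 without allylic transposition.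

**Step 2**
Reactants: 3 ethyl (6E,10E)-2,7,11,15-tetramethyl-3-oxohexadeca-6,10,14-trienoate
Product: 4 ethyl (2Z,6E,10E)-2,7,11,15-tetramethyl-3-(trifluoromethylsulfonyloxy)hexadeca-2,6,10,14-tetraenoate
Conditions: NaH, THF, 0 °C; PhNTf2, 0 °C to rt
Reagents that add atoms: N-phenyl-bis(trifluoromethanesulfonimide), O=S(=O)(N(c1ccccc1)S(=O)(=O)C(F)(F)F)C(F)(F)F
Why: Stereoselective enol triflate formation, in which O-sulfonylation of the sodium-chelated enolate of the α-methyl β-keto ester should place the triflate cis to the ester.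

**Step 3**
Reactants: 4 ethyl (2Z,6E,10E)-2,7,11,15-tetramethyl-3-(trifluoromethylsulfonyloxy)hexadeca-2,6,10,14-tetraenoate
Product: 5 ethyl (2E,6E,10E)-2,3,7,11,15-pentamethylhexadeca-2,6,10,14-tetraenoate
Conditions: MeMgBr, Fe(acac)3 (5 mol %), THF/NMP, −30 °C
Reagents that add atoms: methylmagnesium bromide, C[Mg]Br
Why: Iron-catalysed Kumada-type coupling of an enol triflate should replace the triflate by methyl with retention of geometry, faster than Grignard addition to the ester at this temperature.

**Step 4**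
Reactants: 5 ethyl (2E,6E,10E)-2,3,7,11,15-pentamethylhexadeca-2,6,10,14-tetraenoate
Product: 6 (2E,6E,10E)-2,3,7,11,15-pentamethylhexadeca-2,6,10,14-tetraen-1-ol
Conditions: i-Bu2AlH (2.5 equiv), CH2Cl2, −78 to 0 °C; Rochelle salt
Reagents that add atoms: none
Why: 1,2-Reduction of the conjugated ester by i-Bu2AlH should give the allylic alcohol and leave the isolated alkenes alone.

**Step 5**
Reactants: 6 (2E,6E,10E)-2,3,7,11,15-pentamethylhexadeca-2,6,10,14-tetraen-1-ol
Product: 7 [(2S,3S)-2,3-dimethyl-3-[(3E,7E)-4,8,12-trimethyltrideca-3,7,11-trien-1-yl]oxiran-2-yl]methanol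
Conditions: Ti(Oi-Pr)4 (10 mol %), L-(+)-diethyl tartrate (12 mol %), t-BuOOH, 4 Å MS, CH2Cl2, −20 °C
Reagents that add atoms: tert-butyl hydroperoxide, CC(C)(C)OO
Why: Sharpless asymmetric epoxidation touches only the allylic alcohol double bond, and L-(+)-tartrate should deliver oxygen in the same facial sense as in geraniol → (2S,3S)-2,3-epoxygeraniol, which sets both adjacent stereocentres from the (E) tetrasubstituted alkene.

**Step 6**
Reactants: 7 [(2S,3S)-2,3-dimethyl-3-homofarnesyloxiran-2-yl]methanol
Product: 8 (2R,3S)-2-(iodomethyl)-2,3-dimethyl-3-homofarnesyloxirane (spatial arrangement unchanged from 7)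
Conditions: PPh3, I2, imidazole, CH2Cl2, 0 °C
Reagents that add atoms: iodine, II
Why: Appel-type iodination of the primary alcohol runs under near-neutral conditions, so the acid-labile epoxide and its stereocentres should not be touched.

**Step 7**
Reactants: 8 (2R,3S)-2-(iodomethyl)-2,3-dimethyl-3-homofarnesyloxirane; 1 ethyl 2-methyl-3-oxobutanoate
Product: 9 ethyl 5-[(2S,3S)-2,3-dimethyl-3-homofarnesyloxiran-2-yl]-2-methyl-3-oxopentanoate
Conditions: 1, NaH, THF, 0 °C; n-BuLi (titrated, 1.0 equiv), 0 °C; 8, −78 to 0 °C; aq NH4Cl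
Reagents that add atoms: none
Why: Second acetoacetate dianion alkylation, in which SN2 attack of the γ-carbanion on the primary oxiranylmethyl iodide should be much faster than attack on either fully substituted oxirane carbon.

**Step 8**
Reactants: 9 ethyl 5-[(2S,3S)-2,3-dimethyl-3-homofarnesyloxiran-2-yl]-2-methyl-3-oxopentanoate
Product: 10 ethyl (2Z)-5-[(2S,3S)-2,3-dimethyl-3-homofarnesyloxiran-2-yl]-2-methyl-3-(trifluoromethylsulfonyloxy)pent-2-enoate
Conditions: NaH, THF, 0 °C; PhNTf2, 0 °C to rt; pH 7 buffer
Reagents that add atoms: N-phenyl-bis(trifluoromethanesulfonimide), O=S(=O)(N(c1ccccc1)S(=O)(=O)C(F)(F)F)C(F)(F)F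
Why: Stereoselective enol triflate formation from the chelated sodium enolate as in step 2, with a mild triflating agent and basic medium that the epoxide should tolerate.

**Step 9**
Reactants: 10 ethyl (2Z)-5-[(2S,3S)-2,3-dimethyl-3-homofarnesyloxiran-2-yl]-2-methyl-3-(trifluoromethylsulfonyloxy)pent-2-enoate; 11 but-3-en-1-yl acetate
Product: 13 ethyl (2E)-3-(4-acetoxybutyl)-5-[(2S,3S)-2,3-dimethyl-3-homofarnesyloxiran-2-yl]-2-methylpent-2-enoate, via 4-acetoxybutyl-9-BBN 12 (not isolated)
Conditions: 11, 9-BBN-H, THF, 0 °C to rt; then 10, Pd(dppf)Cl2 (5 mol %), AsPh3, aq K3PO4, DMF, rt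
Reagents that add atoms: none
Why: B-alkyl Suzuki–Miyaura coupling, in which anti-Markovnikov hydroboration of the terminal alkene and palladium-catalysed coupling with the enol triflate should proceed with retention and place the four-carbon chain cis to the ester on the tetrasubstituted double bond.

**Step 10**
Reactants: 13 ethyl (2E)-3-(4-acetoxybutyl)-5-[(2S,3S)-2,3-dimethyl-3-homofarnesyloxiran-2-yl]-2-methylpent-2-enoate
Product: 14 (2E)-5-[(2S,3S)-2,3-dimethyl-3-homofarnesyloxiran-2-yl]-3-(4-hydroxybutyl)-2-methylpent-2-enoic acid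
Conditions: LiOH·H2O, THF/MeOH/H2O, 45 °C; AcOH/NaOAc buffer to pH 5.5, 0 °C; used at once
Reagents that add atoms: lithium hydroxide, [Li+].[OH-]
Why: Saponification should cleave both the acetate and the hindered conjugated ester, the fully substituted epoxide is inert to hydroxide, and the buffered work-up avoids acid opening.

**Step 11**
Reactants: 14 (2E)-5-[(2S,3S)-2,3-dimethyl-3-homofarnesyloxiran-2-yl]-3-(4-hydroxybutyl)-2-methylpent-2-enoic acid
Product: 15 (3E)-4-{2-[(2S,3S)-2,3-dimethyl-3-homofarnesyloxiran-2-yl]ethyl}-3-methyl-5,6,7,8-tetrahydro-2H-oxocin-2-one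
Conditions: 2-methyl-6-nitrobenzoic anhydride, DMAP (3 equiv), CH2Cl2, slow addition, 2 mM, rt
Reagents that add atoms: none
Why: Shiina macrolactonization (mixed anhydride, acyl transfer by DMAP) at high dilution should close the eight-membered ring, which is feasible because carboxyl and chain are held cis on the tetrasubstituted double bond.

**Step 12**
Reactants: 15 (3E)-4-{2-[(2S,3S)-2,3-dimethyl-3-homofarnesyloxiran-2-yl]ethyl}-3-methyl-5,6,7,8-tetrahydro-2H-oxocin-2-one
Product: 17 bicyclic lactone (cyclohexane fused to the eight-membered α-methyl-α,β-unsaturated lactone; tertiary alcohol and quaternary methyl/homofarnesyl carbon and ring CH as in iridal), via silyl ketene acetal 16 (not isolated)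
Conditions: LiN(i-Pr)2, THF, −78 °C; Me3SiCl, −78 °C; volatiles removed, LiCl filtered off (pentane); MeAlCl2 (1.5 equiv), CH2Cl2, −78 °C; aq NaHCO3/Rochelle salt
Reagents that add atoms: none
Why: Proposed new method: LiN(i-Pr)2 should deprotonate the ring CH2 that is γ to the carbonyl and held cis to it (the exocyclic γ′-CH2 is trans), O-silylation should give the cyclic vinylketene silyl acetal 16, and MeAlCl2 should then activate the tetrasubstituted epoxide so that the dienolate γ-carbon opens it at the distal oxirane carbon with anti (SN2-like) geometry while the silyloxycarbenium ion collapses to the conjugated lactone; the closest known reaction types are the MeAlCl2-promoted epoxide-initiated cation–olefin cyclization terminated by a silyl enol ether and the γ-selective vinylogous Mukaiyama reaction. The cyclohexane closes 6-endo with respect to both the γ,δ-double bond and the epoxide (both oxirane carbons become ring members), since attack at the proximal oxirane carbon would be a 5-endo-trig closure and α-attack would have to join two fully substituted carbons. The quaternary carbon forms by inversion at the (3S) oxirane carbon and the carbinol carbon keeps its C–O bond, so both are controlled by the Sharpless epoxide. The ring CH is controlled by a chair transition state (C–O bond anti to the forming bond, oxygen equatorial) in which the γ,δ-double bond, locked cis inside the eight-membered ring, puts the ring CH2 chain equatorial and the hydrogen axial. The same ring holds the diene s-cis, so the new tetrasubstituted double bond can only form with the carbonyl carbon cis to the new CH stereocentre, which is the (Z) geometry of the enal. The selectivities needed are γ over α and γ′, cyclization over semipinacol rearrangement of the epoxide, and no proton-induced reaction of the homofarnesyl alkenes; the ring-fixed dienolate, the low temperature and the proton-scavenging methylaluminium reagent are expected to secure them.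

**Step 13**
Reactants: 17 bicyclic lactone
Product: 18 triol (iridal with CH2OH in place of CHO)
Conditions: i-Bu2AlH (5 equiv), CH2Cl2, −78 to 0 °C; Rochelle salt
Reagents that add atoms: none
Why: i-Bu2AlH should reduce the conjugated lactone by 1,2-addition through the lactol to the allylic alcohol and the 3-hydroxypropyl chain, which removes the temporary ring without moving the double bond or changing its geometry.

**Step 14**
Reactants: 18 triol
Product: 19 iridal
Conditions: MnO2 (activated, excess), CH2Cl2, rt, dark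
Reagents that add atoms: none
Why: MnO2 oxidation is selective for allylic alcohols, so only the allylic CH2OH should become the aldehyde while the saturated primary and tertiary alcohols remain and the (Z) geometry is kept.

**Compound list**
1 | ethyl 2-methyl-3-oxobutanoate (racemic) | CCOC(=O)C(C)C(C)=O | starting material
2 | (2E,6E)-farnesyl bromide | CC(C)=CCC/C(C)=C/CC/C(C)=C/CBr | starting material
3 | ethyl (6E,10E)-2,7,11,15-tetramethyl-3-oxohexadeca-6,10,14-trienoate (C-2 epimers) | CCOC(=O)C(C)C(=O)CC/C=C(C)/CC/C=C(C)/CCC=C(C)C | intermediate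
4 | ethyl (2Z,6E,10E)-2,7,11,15-tetramethyl-3-(trifluoromethylsulfonyloxy)hexadeca-2,6,10,14-tetraenoate | CCOC(=O)/C(C)=C(OS(=O)(=O)C(F)(F)F)/CC/C=C(C)/CC/C=C(C)/CCC=C(C)C | intermediate
5 | ethyl (2E,6E,10E)-2,3,7,11,15-pentamethylhexadeca-2,6,10,14-tetraenoate | CCOC(=O)/C(C)=C(C)/CC/C=C(C)/CC/C=C(C)/CCC=C(C)C | intermediate
6 | (2E,6E,10E)-2,3,7,11,15-pentamethylhexadeca-2,6,10,14-tetraen-1-ol (2-methylgeranylgeraniol) | OC/C(C)=C(C)/CC/C=C(C)/CC/C=C(C)/CCC=C(C)C | intermediate
7 | [(2S,3S)-2,3-dimethyl-3-homofarnesyloxiran-2-yl]methanol | OC[C@]1(C)O[C@@]1(C)CC/C=C(C)/CC/C=C(C)/CCC=C(C)C | intermediate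
8 | (2R,3S)-2-(iodomethyl)-2,3-dimethyl-3-homofarnesyloxirane | IC[C@]1(C)O[C@@]1(C)CC/C=C(C)/CC/C=C(C)/CCC=C(C)C | intermediate
9 | ethyl 5-[(2S,3S)-2,3-dimethyl-3-homofarnesyloxiran-2-yl]-2-methyl-3-oxopentanoate (C-2 epimers) | CCOC(=O)C(C)C(=O)CC[C@]1(C)O[C@@]1(C)CC/C=C(C)/CC/C=C(C)/CCC=C(C)C | intermediate
10 | ethyl (2Z)-5-[(2S,3S)-2,3-dimethyl-3-homofarnesyloxiran-2-yl]-2-methyl-3-(trifluoromethylsulfonyloxy)pent-2-enoate | CCOC(=O)/C(C)=C(OS(=O)(=O)C(F)(F)F)/CC[C@]1(C)O[C@@]1(C)CC/C=C(C)/CC/C=C(C)/CCC=C(C)C | intermediate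
11 | but-3-en-1-yl acetate | CC(=O)OCCC=C | starting material
12 | 4-(9-borabicyclo[3.3.1]nonan-9-yl)butyl acetate | CC(=O)OCCCCB1C2CCCC1CCC2 | intermediate
13 | ethyl (2E)-3-(4-acetoxybutyl)-5-[(2S,3S)-2,3-dimethyl-3-homofarnesyloxiran-2-yl]-2-methylpent-2-enoate (ester cis to the acetoxybutyl chain) | CCOC(=O)/C(C)=C(CCCCOC(C)=O)/CC[C@]1(C)O[C@@]1(C)CC/C=C(C)/CC/C=C(C)/CCC=C(C)C | intermediate
14 | (2E)-5-[(2S,3S)-2,3-dimethyl-3-homofarnesyloxiran-2-yl]-3-(4-hydroxybutyl)-2-methylpent-2-enoic acid | OC(=O)/C(C)=C(CCCCO)/CC[C@]1(C)O[C@@]1(C)CC/C=C(C)/CC/C=C(C)/CCC=C(C)C | intermediate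
15 | (3E)-4-{2-[(2S,3S)-2,3-dimethyl-3-homofarnesyloxiran-2-yl]ethyl}-3-methyl-5,6,7,8-tetrahydro-2H-oxocin-2-one | C/C1=C(\CC[C@]2(C)O[C@@]2(C)CC/C=C(C)/CC/C=C(C)/CCC=C(C)C)CCCCOC1=O | intermediate
16 | 4-{2-[(2S,3S)-2,3-dimethyl-3-homofarnesyloxiran-2-yl]ethyl}-3-methyl-2-(trimethylsilyloxy)-7,8-dihydro-6H-oxocine (ring double bonds C2=C3 and C4=C5, both cis in the ring) | C[Si](C)(C)O/C1=C(\C)/C(CC[C@]2(C)O[C@@]2(C)CC/C=C(C)/CC/C=C(C)/CCC=C(C)C)=C\CCCO1 | intermediate
17 | bicyclic lactone: eight-membered α-methyl-α,β-unsaturated lactone fused to the cyclohexane that carries C(CH3)(OH), C(CH3)(homofarnesyl) and the ring CH, configured as in iridal | CC(C)=CCC/C(C)=C/CC/C(C)=C/CC[C@@]1(C)[C@@H]2CCCOC(=O)/C(C)=C2/CC[C@]1(C)O | intermediate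
18 | triol: iridal with the aldehyde reduced to CH2OH, (Z) double bond | CC(C)=CCC/C(C)=C/CC/C(C)=C/CC[C@@]1(C)[C@H](CCCO)/C(=C(/C)CO)CC[C@]1(C)O | intermediate
19 | iridal | CC(C)=CCC/C(C)=C/CC/C(C)=C/CC[C@@]1(C)[C@H](CCCO)/C(=C(/C)C=O)CC[C@]1(C)O | target

**Step count and risks**
Total steps: 14. Longest linear sequence: 14 steps (from 1 and 2; 11 enters at step 9).

Steps most likely to fail:

1. Step 12. The epoxide may rearrange by a 1,2-shift to a ketone before the carbon nucleophile arrives, deprotonation may occur at the exocyclic γ′-position, or the ketene acetal may be hydrolysed before cyclization. The fallback uses known reaction types, sets out from 8 and comes back at 17. γ-Alkylation of the dianion of dimethyl (2-oxopropyl)phosphonate with 8 should give the keto phosphonate F1. Horner–Wadsworth–Emmons reaction with 3-(tert-butyldimethylsilyloxy)propanal (Ba(OH)2, THF/H2O) should give the (E)-enone F2. RhCl(PPh3)3-catalysed 1,4-hydrosilylation with Et3SiH should give the regiodefined (Z)-triethylsilyl enol ether F3. MeAlCl2 (CH2Cl2, −78 °C), an epoxide-initiated cyclization terminated by a silyl enol ether, should give the cyclohexanone F4 with the same three stereocentres. Bu4NF should give the hydroxy ketone F5, and 2-bromopropanoyl bromide/pyridine the bromo ester F6. SmI2 (THF, high dilution) should effect an intramolecular Reformatsky reaction, and in situ acetylation of the samarium aldolate (Ac2O, DMAP) should give the β-acetoxy lactone F7. DBU then eliminates acetic acid to the ring-constrained (Z)-lactone 17.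

2. Step 11. Intermolecular esterification (oligomers) may outrun closure of the medium ring, and the free carboxylic acid may open the epoxide while waiting. The fallback closes the same ring at a different bond, sets out from 10 and comes back at 15. Stille coupling of 10 with allyltributylstannane (Pd(PPh3)4, LiCl, THF) should give the allylated ester F8. Saponification (LiOH) should give the acid F9, kept as its salt, and O-alkylation with allyl bromide (Cs2CO3, DMF) the allyl ester F10. Ring-closing metathesis of the two vinyl groups with the second-generation Grubbs catalyst at high dilution should give the eight-membered dienyl lactone F11. Diimide (2-nitrobenzenesulfonylhydrazide, Et3N) should reduce the cis-disubstituted ring double bond much faster than the trisubstituted and conjugated tetrasubstituted ones and give 15.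

3. Step 7. Iodine–lithium exchange or electron transfer at the oxiranylmethyl iodide may fragment the epoxide to the tertiary allylic alkoxide, and substitution at the neopentyl-like carbon may be slow. The fallback builds the same two-carbon link by olefination and acylation, sets out from 7 and comes back at 9. Parikh–Doering oxidation of 7 should give the epoxy aldehyde F12. Wittig reaction with N-methoxy-N-methyl-2-(triphenylphosphoranylidene)acetamide should give the (E)-enamide F13. Diimide reduction of the disubstituted conjugated double bond should give the saturated Weinreb amide F14. Acylation of the lithium enolate of ethyl propanoate (LiN(i-Pr)2, THF, −78 °C) by F14 should give 9.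

**Further compounds**
F1 | step 12 | dimethyl {4-[(2S,3S)-2,3-dimethyl-3-homofarnesyloxiran-2-yl]-2-oxobutyl}phosphonate | COP(=O)(OC)CC(=O)CC[C@]1(C)O[C@@]1(C)CC/C=C(C)/CC/C=C(C)/CCC=C(C)C
F2 | step 12 | (4E)-7-(tert-butyldimethylsilyloxy)-1-[(2S,3S)-2,3-dimethyl-3-homofarnesyloxiran-2-yl]hept-4-en-3-one | CC(C)(C)[Si](C)(C)OCC/C=C/C(=O)CC[C@]1(C)O[C@@]1(C)CC/C=C(C)/CC/C=C(C)/CCC=C(C)C
F3 | step 12 | (Z)-triethylsilyl enol ether of the saturated ketone from F2 (silyloxy cis to the silyloxypropyl-bearing CH2) | CC[Si](CC)(CC)O/C(=C\CCCO[Si](C)(C)C(C)(C)C)CC[C@]1(C)O[C@@]1(C)CC/C=C(C)/CC/C=C(C)/CCC=C(C)C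
F4 | step 12 | 2-[3-(tert-butyldimethylsilyloxy)propyl]-4-hydroxy-3,4-dimethyl-3-homofarnesylcyclohexan-1-one, ring stereocentres as in iridal | CC(C)=CCC/C(C)=C/CC/C(C)=C/CC[C@@]1(C)[C@H](CCCO[Si](C)(C)C(C)(C)C)C(=O)CC[C@]1(C)O
F5 | step 12 | 4-hydroxy-2-(3-hydroxypropyl)-3,4-dimethyl-3-homofarnesylcyclohexan-1-one | CC(C)=CCC/C(C)=C/CC/C(C)=C/CC[C@@]1(C)[C@H](CCCO)C(=O)CC[C@]1(C)O
F6 | step 12 | 3-(3-hydroxy-2,3-dimethyl-2-homofarnesyl-6-oxocyclohexyl)propyl 2-bromopropanoate (bromide epimers) | CC(C)=CCC/C(C)=C/CC/C(C)=C/CC[C@@]1(C)[C@H](CCCOC(=O)C(C)Br)C(=O)CC[C@]1(C)O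
F7 | step 12 | β-acetoxy lactone: saturated eight-membered lactone fused to the cyclohexane, acetoxy on the former ketone carbon (mixture at the two new centres) | CC(C)=CCC/C(C)=C/CC/C(C)=C/CC[C@@]1(C)[C@@H]2CCCOC(=O)C(C)C2(OC(C)=O)CC[C@]1(C)O
F8 | step 11 | ethyl (2Z)-3-allyl-5-[(2S,3S)-2,3-dimethyl-3-homofarnesyloxiran-2-yl]-2-methylpent-2-enoate (ester cis to allyl) | CCOC(=O)/C(C)=C(CC=C)/CC[C@]1(C)O[C@@]1(C)CC/C=C(C)/CC/C=C(C)/CCC=C(C)C
F9 | step 11 | (2Z)-3-allyl-5-[(2S,3S)-2,3-dimethyl-3-homofarnesyloxiran-2-yl]-2-methylpent-2-enoic acid | OC(=O)/C(C)=C(CC=C)/CC[C@]1(C)O[C@@]1(C)CC/C=C(C)/CC/C=C(C)/CCC=C(C)C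
F10 | step 11 | allyl (2Z)-3-allyl-5-[(2S,3S)-2,3-dimethyl-3-homofarnesyloxiran-2-yl]-2-methylpent-2-enoate | C=CCOC(=O)/C(C)=C(CC=C)/CC[C@]1(C)O[C@@]1(C)CC/C=C(C)/CC/C=C(C)/CCC=C(C)C
F11 | step 11 | (3Z,6Z)-4-{2-[(2S,3S)-2,3-dimethyl-3-homofarnesyloxiran-2-yl]ethyl}-3-methyl-5,8-dihydro-2H-oxocin-2-one | C/C1=C(\CC[C@]2(C)O[C@@]2(C)CC/C=C(C)/CC/C=C(C)/CCC=C(C)C)C/C=C\COC1=O
F12 | step 7 | 2,3-dimethyl-3-homofarnesyloxirane-2-carbaldehyde, stereocentres spatially as in 7 | O=C[C@]1(C)O[C@@]1(C)CC/C=C(C)/CC/C=C(C)/CCC=C(C)C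
F13 | step 7 | (2E)-3-(2,3-dimethyl-3-homofarnesyloxiran-2-yl)-N-methoxy-N-methylprop-2-enamide | CON(C)C(=O)/C=C/[C@]1(C)O[C@@]1(C)CC/C=C(C)/CC/C=C(C)/CCC=C(C)C
F14 | step 7 | 3-[(2S,3S)-2,3-dimethyl-3-homofarnesyloxiran-2-yl]-N-methoxy-N-methylpropanamide | CON(C)C(=O)CC[C@]1(C)O[C@@]1(C)CC/C=C(C)/CC/C=C(C)/CCC=C(C)C
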